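## The problem

The target 17 is a trans-isoflavan-4-ol: a 6,7,8-trimethoxychroman (rings A and C; O1, C2, C3, C4, C4a, C5–C8, C8a) that carries a 2,5-dihydroxy-3,4-dimethoxyphenyl group (ring B, C1'–C6') on C3 and a hydroxyl on C4, configured (3S,4R). Ring C holds only three sp3 atoms, so the synthesis has to join two fully oxygenated arenes through a three-carbon bridge and close one C–O bond without touching five methyl ethers. The two stereocentres are adjacent: C3 can only be set when its C–C (or C–H) bond is made and cannot be corrected afterwards, whereas C4 is a benzylic carbinol that ionises easily and can therefore be steered by C3 toward the trans, diequatorial arrangement. That ease of ionisation is also the main hazard, because C4 lies ortho to O1 and para to the C7 methoxy group: acid turns the carbinol into a cation that loses H3 (isoflav-3-ene, C3 erased) or is trapped by the 2'-hydroxyl (pterocarpan). Ring B is a hydroquinone and is oxidised to the quinone by air, fastest under base. The free hydroquinone and the C4 carbinol can therefore meet only at the very end, under non-acidic, oxygen-free conditions, and acid-labile or hydrogenolytic masks on ring B are poor choices. What allows a short route is that C2 is an isolated methylene at the formaldehyde oxidation level between O1 and C3, and that a cation at C4 is exactly the one ring A stabilises best: O1, a one-carbon electrophile and the C3=C4 bond of a stilbene are all that ring C needs.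

## Retrosynthesis

**Target 17 to diacetate 16.** The first cut is at the two phenolic O–H bonds of ring B, which become acetates. Benzyl ethers would have to leave by hydrogenolysis next to an activated benzylic C4–O bond, and acetal ethers need acid, which ionises C4; aryl acetates leave under mild base. The acetates also serve the ring-forming step: they deactivate ring B toward electrophiles, make a cation on C3 unattractive, and an acylated O2' cannot close onto C4. Compound 16 is no simpler in skeleton but is air-stable. The forward step must be a methanolysis that is oxygen-free and never acidic.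

**Diacetate 16 to stilbene 12 and formaldehyde 2.** Three bonds of ring C are cut at once: O1–C2, C2–C3 and the C4–O bond of the carbinol. Cutting only O1–C2 (etherification of a 1,3-diol) or only at C4 (reduction of an isoflavanone) would leave both stereocentres to a separate asymmetric sequence. Taking C2 out entirely removes ring C and both stereocentres and leaves the flat, achiral (E)-stilbene 12, whose phenol oxygen is homoallylic to C3=C4. Forward, the phenol and 2 give hemiformal 13, a chiral strong Brønsted acid ionises it to oxocarbenium ion 14, C2 attacks C3 to give the ring-A-stabilised cation 15, and water completes C4. The reaction must engage the phenol before the alkene, close 6-endo, select one alkene face (C3) and add water trans to ring B (C4).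

**Stilbene 12 to vinylphenol 5 and aryl bromide 11.** The C3–C1' bond is cut (Mizoroki–Heck). A cut through C3=C4 (olefination of aldehyde 4) would need a ring-B benzylic phosphorus reagent, several steps longer to make than 11, and would give E/Z mixtures; the Heck reaction is inherently E-selective. Both fragments are simple pentasubstituted benzenes. The forward reaction must be mild enough that the acetates of 11 do not move to the free phenol of 5.

**Vinylphenol 5 to aldehyde 4, and 4 to phenol 1 and formaldehyde 2.** The vinyl CH2 is removed (Wittig methylenation), then the formyl carbon, the future C4, is cut from the arene. In 1 only one ortho position is free and the para position is blocked, so magnesium-mediated ortho-formylation with 2 (through salicyl alcohol 3) can give only 4. All three ring-A methoxy groups come with the starting material.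

**Aryl bromide 11 to 2,3-dimethoxyphenol 6.** The acetates are cut back to bromoquinone 9 (reductive acetylation through hydroquinone 10, never isolated). The C–Br bond is cut back to quinone 7 (bromine addition to dibromide 8, then loss of HBr). The second ring oxygen is cut back to phenol 6 (para-oxidation). Bromination at the quinone stage is preferred because 7 is symmetric, so C5 and C6 are equivalent, and the first bromine slows a second addition.

## Roads not taken

**Alternative 1:** Three-component conjunctive coupling across C3 and C4. The cut is at C4–C4a and C3–C1', leaving ring C open.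
- Forward key step: it would deliver the syn-1,2-diaryl-3-silyloxypropyl pinacol boronate A1 (boron on C4, ring B on C3, configured as in the target). The boronate complex formed from the ring-A aryllithium A2 (O1 as a methoxymethyl ether) and the (E)-alkenyl boronate A3 (bringing C4, C3 and C2) would meet the arylpalladium species from ring-B bromide A4 under Pd(OAc)2 and a chiral bisphosphine. 1,2-Migration of ring A to C4 and reductive elimination at C3 set both centres.
- Merits: a catalyst-controlled, stereospecific reaction of an established type. C4 is fixed kinetically by stereoretentive C–B oxidation, independent of carbinol stability. The route is fully convergent.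
- Weak points: no ring is formed, so boron oxidation, desilylation, removal of the methoxymethyl group, O1–C2 etherification and debenzylation still follow. The methoxymethyl ether needs acid beside the C4 carbinol, and the benzyl ethers need hydrogenolysis beside the C4–O bond. A3 is β-substituted and A2 and A4 are both ortho-substituted, which is the edge of this coupling, and halide from A4 can interfere with the cationic palladium species it needs.
- Comparison: in predictability of absolute and relative configuration this road is ahead, since it rests on a proven asymmetric manifold. The chosen plan sets against it that ring C and both stereocentres arise in one step from an achiral precursor, that the whole route is eight steps against roughly twice as many, and that its only deprotection is basic.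

**Alternative 2:** Benzofuran to chromene by one-carbon insertion. C3 is the inserted atom: C2–C3 and C3–C4 are cut.
- Forward key step: it would give 3-bromo-2-ethoxy-6,7,8-trimethoxy-2H-chromene A5 as a racemic acetal. Dibromocarbene (bromoform, base) cyclopropanates the furan double bond of 5,6,7-trimethoxybenzofuran A6, the adduct opens with loss of bromide, and ethoxide adds at C2. Cross-coupling at C3–Br with a ring-B boron reagent and ionic reduction of the acetal would give the isoflav-3-ene A7, and asymmetric hydroboration–oxidation would set C3 and C4 trans by syn addition.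
- Merits: every step is of a known type, the C3 bromide accepts any ring B, and the trans relationship is enforced by the mechanism of hydroboration.
- Weak points: the key step makes no stereocentre and creates a C2 acetal that must be reduced away under acid. A6 itself takes several steps from phenol 1. The carbene may also attack the trimethoxy arene. Enantioselectivity rests on a stoichiometric chiral borane and a hindered trisubstituted alkene, and the oxidative work-up is hostile to a masked hydroquinone.
- Comparison: this is the more conservative road and its individual steps are more reliable. The chosen plan is about half as long, catalytic in the stereo-defining step and free of the redox detour at C2. The hydroboration endgame of this road is kept as the fallback for step 7.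

**Alternative 3:** Ring A by Dötz benzannulation. The cut goes through ring A: C5–C6, C4a–C8a and C8–C8a.
- Forward key step: it would give phenol A8 with the C8a hydroxyl free and the bis-silylated C4–C3–C2 chain ortho to it. The chromium carbene complex A9, (CO)5Cr=C(OMe)C(OMe)=CHOMe, reacts with terminal alkyne A10, which already holds both stereocentres, by alkyne insertion, CO insertion and electrocyclisation.
- Merits: O1 emerges unprotected and differentiated from the three methoxy groups. The regiochemistry of terminal alkynes in this annulation is dependable. The stereocentres can be secured beforehand by auxiliary-based aldol chemistry.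
- Weak points: ring A is the part of the molecule that can be bought (as 1), so building it spends effort where none is needed. A9 is not a standard carbene complex and needs stoichiometric zerovalent chromium. The electron-rich phenol is oxidation-prone on decomplexation. The key step creates no stereocentre, and ring closure plus removal of two silyl and two benzyl ethers still follow.
- Comparison: its one real advantage is stereochemistry from a thoroughly proven aldol. The chosen plan sets against it a route less than half as long and no stoichiometric transition metal.

Key step: step 7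

Assumption: 1, 2 (as paraformaldehyde) and 6 are taken as commercial, and the step 7 acid is used as whichever enantiomer delivers (3S), since the sense of induction cannot be predicted.

## Route

Step 1
Reactants: 1 2,3,4-trimethoxyphenol; 2 formaldehyde (used as paraformaldehyde)
Product: 4 2-hydroxy-3,4,5-trimethoxybenzaldehyde, via salicyl alcohol 3 (not isolated)
Conditions: MgCl2, Et3N, (CH2O)n, MeCN, reflux; then 1 M HCl
Reagents that add atoms: none
Why: Casnati–Skattebøl ortho-formylation: the magnesium phenoxide delivers 2 to the only free ortho carbon, and the chelated benzylic alkoxide 3 is oxidised to the aldehyde by hydride transfer to a second molecule of 2; the para position is blocked, so no isomer can form.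

Step 2
Reactants: 4 2-hydroxy-3,4,5-trimethoxybenzaldehyde
Product: 5 2-ethenyl-4,5,6-trimethoxyphenol
Conditions: Ph3PCH3Br (2.5 equiv), KOtBu (2.4 equiv), THF, 0 → 25 °C; aq NH4Cl
Reagents that add atoms: methyltriphenylphosphonium bromide, C[P+](c1ccccc1)(c1ccccc1)c1ccccc1.[Br-]
Why: Wittig methylenation; the first equivalent of ylide is spent on the phenol and the second converts the phenoxide aldehyde into the styrene, the standard way from salicylaldehydes to 2-vinylphenols.

Step 3
Reactants: 6 2,3-dimethoxyphenol
Product: 7 2,3-dimethoxy-1,4-benzoquinone
Conditions: (KSO3)2NO (2.2 equiv), KH2PO4 buffer, H2O/acetone, 0 → 25 °C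
Reagents that add atoms: potassium nitrosodisulfonate, [K+].[K+].[O]N(S(=O)(=O)[O-])S(=O)(=O)[O-]
Why: Teuber oxidation: the phenoxyl radical couples with a second nitrosodisulfonate radical at the free para carbon and loses imidodisulfonate, which gives the para-quinone of a phenol whose para position is open.

Step 4
Reactants: 7 2,3-dimethoxy-1,4-benzoquinone
Product: 9 5-bromo-2,3-dimethoxy-1,4-benzoquinone, via trans-dibromide 8 (not isolated)
Conditions: Br2 (1.05 equiv), CH2Cl2, 0 °C; then NaOAc, AcOH, 25 °C
Reagents that add atoms: bromine, BrBr
Why: Addition of bromine to the unsubstituted C5=C6 bond and base-induced loss of HBr from the α-bromo ketone; C5 and C6 of 7 are equivalent, the methoxylated double bond bears no hydrogen and cannot follow this addition–elimination, and the vinyl bromide formed is less prone to a second addition.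

Step 5
Reactants: 9 5-bromo-2,3-dimethoxy-1,4-benzoquinone
Product: 11 5-bromo-2,3-dimethoxy-1,4-phenylene diacetate, via bromohydroquinone 10 (not isolated)
Conditions: Zn dust, Ac2O, NaOAc (cat.), 25 → 50 °C
Reagents that add atoms: acetic anhydride, CC(=O)OC(C)=O
Why: Reductive acetylation: zinc reduces the quinone to the hydroquinone zinc salt, which is acetylated in place, so the air-sensitive 10 is never handled; zinc in acetic anhydride leaves aryl bromides intact.

Step 6
Reactants: 5 2-ethenyl-4,5,6-trimethoxyphenol; 11 5-bromo-2,3-dimethoxy-1,4-phenylene diacetate
Product: 12 (E)-2-[2-(2,5-diacetoxy-3,4-dimethoxyphenyl)ethenyl]-4,5,6-trimethoxyphenol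
Conditions: Pd2(dba)3 (2.5 mol %), [HP(t-Bu)3]BF4 (10 mol %), Cy2NMe (1.2 equiv), 1,4-dioxane, 25 → 45 °C
Reagents that add atoms: none
Why: Mizoroki–Heck reaction: oxidative addition of the aryl bromide to zerovalent palladium, syn insertion of the terminal alkene with aryl at the unsubstituted carbon and syn β-hydride elimination give the (E)-stilbene; the bulky electron-rich phosphine lets an ortho-substituted bromide react near room temperature, and the hindered amine keeps acetyl transfer to the phenol slow.

Step 7
Reactants: 12 (E)-2-[2-(2,5-diacetoxy-3,4-dimethoxyphenyl)ethenyl]-4,5,6-trimethoxyphenol; 2 formaldehyde (used as paraformaldehyde)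
Product: 16 (3S,4R)-3-(2,5-diacetoxy-3,4-dimethoxyphenyl)-6,7,8-trimethoxychroman-4-ol (3,4-trans), via hemiformal 13 (not isolated), via oxocarbenium ion 14 (not isolated), via C4 benzylic cation 15 (not isolated)
Conditions: (CH2O)n (3 equiv), H2O (5 equiv), imidodiphosphorimidate acid HN[P(=NSO2CF3)(O2C20H10Ar2)]2 (each O2C20H10Ar2 a 3,3'-diaryl-1,1'-binaphthyl-2,2'-diolate of like configuration, Ar = 4-tert-butylphenyl; 5 mol %, using the enantiomer that gives (3S,4R)-16), CHCl3, −20 °C
Reagents that add atoms: water, O
Why: Proposed new method: the phenol of 12 adds to 2 to give hemiformal 13, which the confined strong acid ionises to the aryloxymethyl oxocarbenium ion 14, held as an ion pair with the chiral imidodiphosphorimidate anion. C2 of 14, already bound to O1, attacks C3 of the alkene in a 6-endo-trig closure that forms C2–C3 and closes ring C as the benzylic cation 15, and water then adds to C4 to give 16. The closest known reaction types are the Prins cyclisation of homoallylic alcohols with aldehydes to 4-hydroxytetrahydropyrans (the 2-vinylphenol is a homoallylic alcohol with an arene backbone) and imidodiphosphorimidate-catalysed asymmetric Prins reactions of styrenes with paraformaldehyde. The 6-endo mode is preferred over 5-exo because charge builds up at C4, where ring A stabilises it through O1 and the para C7 methoxy group, whereas 5-exo closure would place it at C3 next to the electron-poor diacetoxyaryl ring. C3 (S) is set in the C2–C3 bond-forming step by the chiral anion, which has to shield one face of the (E)-alkene; this catalyst control is the unproven element. C4 (R) is set by C3: water approaches cation 15 anti to the C3 aryl group, and the resulting trans, diequatorial alcohol is also the more stable epimer, so reversible ionisation at C4 can only improve the outcome. The selectivity needed is reaction through the phenol and not hydroxymethylation of an arene, acid-induced closure of the phenol onto C3 to a dihydrobenzofuran, or capture of C4 by O2'; the two acetates secure it by deactivating ring B, destabilising a C3 cation and masking O2'. Low temperature and an excess of water are chosen so that capture of 15 outruns loss of H3, which would erase the C3 stereocentre.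

Step 8
Reactants: 16 (3S,4R)-3-(2,5-diacetoxy-3,4-dimethoxyphenyl)-6,7,8-trimethoxychroman-4-ol
Product: 17 (3S,4R)-3-(2,5-dihydroxy-3,4-dimethoxyphenyl)-6,7,8-trimethoxychroman-4-ol (3,4-trans; CNP0111047.1)
Conditions: K2CO3 (0.3 equiv), degassed MeOH, argon, 0 °C; degassed pH 6.5 phosphate buffer/EtOAc
Reagents that add atoms: none
Why: Base-catalysed methanolysis (transesterification) of two aryl acetates; phenoxides are good leaving groups, so the esters go at 0 °C, while C3 and C4 are untouched because C4 ionises only under acid, and exclusion of oxygen protects the hydroquinone.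

## Compound list

1 | 2,3,4-trimethoxyphenol | COc1ccc(O)c(OC)c1OC | starting material
2 | formaldehyde (used as paraformaldehyde) | C=O | starting material
3 | 6-(hydroxymethyl)-2,3,4-trimethoxyphenol (present as its magnesium phenoxide) | COc1cc(CO)c(O)c(OC)c1OC | intermediate
4 | 2-hydroxy-3,4,5-trimethoxybenzaldehyde | COc1cc(C=O)c(O)c(OC)c1OC | intermediate
5 | 2-ethenyl-4,5,6-trimethoxyphenol | COc1cc(C=C)c(O)c(OC)c1OC | intermediate
6 | 2,3-dimethoxyphenol | COc1cccc(O)c1OC | starting material
7 | 2,3-dimethoxy-1,4-benzoquinone | COC1=C(OC)C(=O)C=CC1=O | intermediate
8 | (±)-trans-5,6-dibromo-2,3-dimethoxycyclohex-2-ene-1,4-dione (racemate, one enantiomer drawn) | COC1=C(OC)C(=O)[C@@H](Br)[C@H](Br)C1=O | intermediate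
9 | 5-bromo-2,3-dimethoxy-1,4-benzoquinone | COC1=C(OC)C(=O)C(Br)=CC1=O | intermediate
10 | 5-bromo-2,3-dimethoxybenzene-1,4-diol (present as its zinc salt) | COc1c(O)cc(Br)c(O)c1OC | intermediate
11 | 5-bromo-2,3-dimethoxy-1,4-phenylene diacetate | COc1c(OC(C)=O)cc(Br)c(OC(C)=O)c1OC | intermediate
12 | (E)-2-[2-(2,5-diacetoxy-3,4-dimethoxyphenyl)ethenyl]-4,5,6-trimethoxyphenol | COc1cc(/C=C/c2cc(OC(C)=O)c(OC)c(OC)c2OC(C)=O)c(O)c(OC)c1OC | intermediate
13 | aryl hemiformal of 12, (E)-{2-[2-(2,5-diacetoxy-3,4-dimethoxyphenyl)ethenyl]-4,5,6-trimethoxyphenoxy}methanol | COc1cc(/C=C/c2cc(OC(C)=O)c(OC)c(OC)c2OC(C)=O)c(OCO)c(OC)c1OC | intermediate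
14 | O1=C2 oxocarbenium ion of 12 (aryl methylideneoxonium, ion pair with the catalyst anion) | COc1cc(/C=C/c2cc(OC(C)=O)c(OC)c(OC)c2OC(C)=O)c([O+]=C)c(OC)c1OC | intermediate
15 | (3S)-3-(2,5-diacetoxy-3,4-dimethoxyphenyl)-6,7,8-trimethoxychroman-4-ylium (C4 benzylic cation, ion pair with the catalyst anion) | COc1cc2c(c(OC)c1OC)OC[C@H](c1cc(OC(C)=O)c(OC)c(OC)c1OC(C)=O)[CH+]2 | intermediate
16 | (3S,4R)-3-(2,5-diacetoxy-3,4-dimethoxyphenyl)-6,7,8-trimethoxychroman-4-ol (3,4-trans) | COc1cc2c(c(OC)c1OC)OC[C@H](c1cc(OC(C)=O)c(OC)c(OC)c1OC(C)=O)[C@H]2O | intermediate
17 | (3S,4R)-3-(2,5-dihydroxy-3,4-dimethoxyphenyl)-6,7,8-trimethoxychroman-4-ol (3,4-trans) | COc1cc2c(c(OC)c1OC)OC[C@H](c1cc(O)c(OC)c(OC)c1O)[C@H]2O | target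

## Step count and least certain steps

Total: 8 steps. Longest linear sequence: 6 steps (6 → 7 → 9 → 11 → 12 → 16 → 17, steps 3 to 8); the ring-A branch (steps 1 and 2) joins at step 6.

**Step 7 (key step, proposed new method).**
- What may go wrong: activation of formaldehyde at the alkene before the phenol is engaged, so that the intermolecular Prins manifold (dioxane formation, oligomerisation) competes with ring closure. Poor discrimination between the two alkene faces inside the ion pair. Loss of the C3 proton from the benzylic cation in competition with water capture, which erases C3.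
- Fallback with known reactions, setting out from 5 and 11 and coming back at 16: Miyaura borylation of 11 (B2pin2, Pd(dppf)Cl2, KOAc, dioxane) would give the pinacol boronate 2,3-dimethoxy-5-(4,4,5,5-tetramethyl-1,3,2-dioxaborolan-2-yl)-1,4-phenylene diacetate F1. Suzuki–Miyaura coupling of F1 with 2-bromoprop-2-en-1-ol (Pd(dppf)Cl2, CsF, dioxane) would give the 2-arylallyl alcohol 5-(3-hydroxyprop-1-en-2-yl)-2,3-dimethoxy-1,4-phenylene diacetate F2. Mitsunobu etherification of phenol 5 with F2 (PPh3, DIAD, THF) would give the diene 5-[3-(2-ethenyl-4,5,6-trimethoxyphenoxy)prop-1-en-2-yl]-2,3-dimethoxy-1,4-phenylene diacetate F3. Ring-closing metathesis with the second-generation Grubbs catalyst RuCl2(=CHPh)(H2IMes)(PCy3) would close ring C as the isoflav-3-ene 3-(2,5-diacetoxy-3,4-dimethoxyphenyl)-6,7,8-trimethoxy-2H-chromene F4. Asymmetric hydroboration of F4 with monoisopinocampheylborane (IpcBH2, from the enantiomer of α-pinene that delivers 3S), then oxidation with Me3NO, which spares aryl acetates, would return to 16. Boron adds to the less substituted C4 and hydrogen to C3 from the same face, so the 3,4-trans relationship follows from syn addition.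

**Step 6.**
- What may go wrong: base-mediated transfer of acetyl groups from ring B to the free phenol of 5 or 12 during the coupling, and oligomerisation of the electron-rich vinylphenol before it couples.
- Fallback, setting out from 4 and coming back at 12: silylation of 4 (TBSCl, imidazole, DMF) would give 2-(tert-butyldimethylsilyloxy)-3,4,5-trimethoxybenzaldehyde F5. Wittig methylenation would give tert-butyl(2-ethenyl-4,5,6-trimethoxyphenoxy)dimethylsilane F6. Heck coupling of F6 with 11 under the step 6 conditions would give the silyl ether (E)-5-{2-[2-(tert-butyldimethylsilyloxy)-3,4,5-trimethoxyphenyl]ethenyl}-2,3-dimethoxy-1,4-phenylene diacetate F7. Cleavage of the aryl silyl ether with Et3N·3HF in MeCN, an acidic fluoride source that leaves aryl acetates alone, would give 12. No free phenol is then present while base and acetates meet.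

**Step 4.**
- What may go wrong: addition of a second bromine and conjugate addition of bromide or acetate to the very electrophilic bromoquinone.
- Fallback, setting out from 7 and coming back at 11 (bypassing 9): reductive acetylation of 7 (Zn, Ac2O, NaOAc) would give 2,3-dimethoxy-1,4-phenylene diacetate F8, and electrophilic bromination of F8 (NBS, MeCN, catalytic CF3SO3H) would give 11. The two free positions of F8 are equivalent, each para to a methoxy group, and the first bromine deactivates the ring toward a second.

**Step 8.**
- What may go wrong: oxidation of the liberated hydroquinone, present partly as phenoxide, by traces of oxygen, and ionisation at C4 if the work-up turns acidic.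
- Fallback, setting out from 16 and coming back at 17: methanolysis followed by deliberate oxidation of the crude hydroquinone with Ag2O in ether would give the quinone 2-[(3S,4R)-4-hydroxy-6,7,8-trimethoxychroman-3-yl]-5,6-dimethoxy-1,4-benzoquinone F9, which can be purified in air. Reduction of F9 with aqueous Na2S2O4 in a degassed, neutral two-phase system and isolation under argon would return 17.

## Further compounds

F1 | step 7 | 2,3-dimethoxy-5-(4,4,5,5-tetramethyl-1,3,2-dioxaborolan-2-yl)-1,4-phenylene diacetate | COc1c(OC(C)=O)cc(B2OC(C)(C)C(C)(C)O2)c(OC(C)=O)c1OC
F2 | step 7 | 5-(3-hydroxyprop-1-en-2-yl)-2,3-dimethoxy-1,4-phenylene diacetate | OCC(=C)c1cc(OC(C)=O)c(OC)c(OC)c1OC(C)=O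
F3 | step 7 | 5-[3-(2-ethenyl-4,5,6-trimethoxyphenoxy)prop-1-en-2-yl]-2,3-dimethoxy-1,4-phenylene diacetate | COc1cc(C=C)c(OCC(=C)c2cc(OC(C)=O)c(OC)c(OC)c2OC(C)=O)c(OC)c1OC
F4 | step 7 | 3-(2,5-diacetoxy-3,4-dimethoxyphenyl)-6,7,8-trimethoxy-2H-chromene | COc1cc2c(c(OC)c1OC)OCC(c1cc(OC(C)=O)c(OC)c(OC)c1OC(C)=O)=C2
F5 | step 6 | 2-(tert-butyldimethylsilyloxy)-3,4,5-trimethoxybenzaldehyde | COc1cc(C=O)c(O[Si](C)(C)C(C)(C)C)c(OC)c1OC
F6 | step 6 | tert-butyl(2-ethenyl-4,5,6-trimethoxyphenoxy)dimethylsilane | COc1cc(C=C)c(O[Si](C)(C)C(C)(C)C)c(OC)c1OC
F7 | step 6 | (E)-5-{2-[2-(tert-butyldimethylsilyloxy)-3,4,5-trimethoxyphenyl]ethenyl}-2,3-dimethoxy-1,4-phenylene diacetate | COc1cc(/C=C/c2cc(OC(C)=O)c(OC)c(OC)c2OC(C)=O)c(O[Si](C)(C)C(C)(C)C)c(OC)c1OC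
F8 | step 4 | 2,3-dimethoxy-1,4-phenylene diacetate | COc1c(OC(C)=O)ccc(OC(C)=O)c1OC
F9 | step 8 | 2-[(3S,4R)-4-hydroxy-6,7,8-trimethoxychroman-3-yl]-5,6-dimethoxy-1,4-benzoquinone | COc1cc2c(c(OC)c1OC)OC[C@H](C1=CC(=O)C(OC)=C(OC)C1=O)[C@H]2O
A1 | alternative 1 | syn-1-[2-(methoxymethoxy)-3,4,5-trimethoxyphenyl]-2-[2,5-bis(benzyloxy)-3,4-dimethoxyphenyl]-3-(tert-butyldimethylsilyloxy)propyl pinacol boronate | COCOc1c(OC)c(OC)c(OC)cc1[C@H](B1OC(C)(C)C(C)(C)O1)[C@@H](c1cc(OCc2ccccc2)c(OC)c(OC)c1OCc1ccccc1)CO[Si](C)(C)C(C)(C)C
A2 | alternative 1 | 2-(methoxymethoxy)-3,4,5-trimethoxyphenyllithium | [Li]c1cc(OC)c(OC)c(OC)c1OCOC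
A3 | alternative 1 | (E)-3-(tert-butyldimethylsilyloxy)prop-1-enylboronic acid pinacol ester | CC(C)(C)[Si](C)(C)OC/C=C/B1OC(C)(C)C(C)(C)O1
A4 | alternative 1 | 1,4-bis(benzyloxy)-5-bromo-2,3-dimethoxybenzene | COc1c(OCc2ccccc2)cc(Br)c(OCc2ccccc2)c1OC
A5 | alternative 2 | 3-bromo-2-ethoxy-6,7,8-trimethoxy-2H-chromene (racemic acetal) | CCOC1Oc2c(OC)c(OC)c(OC)cc2C=C1Br
A6 | alternative 2 | 5,6,7-trimethoxybenzofuran | COc1cc2ccoc2c(OC)c1OC
A7 | alternative 2 | 3-[2,5-bis(benzyloxy)-3,4-dimethoxyphenyl]-6,7,8-trimethoxy-2H-chromene | COc1cc2c(c(OC)c1OC)OCC(c1cc(OCc3ccccc3)c(OC)c(OC)c1OCc1ccccc1)=C2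
A8 | alternative 3 | 6-{2-[2,5-bis(benzyloxy)-3,4-dimethoxyphenyl]-1,3-bis(tert-butyldimethylsilyloxy)propyl}-2,3,4-trimethoxyphenol (configured as C3 and C4 of the target) | COc1cc([C@H](O[Si](C)(C)C(C)(C)C)[C@@H](c2cc(OCc3ccccc3)c(OC)c(OC)c2OCc2ccccc2)CO[Si](C)(C)C(C)(C)C)c(O)c(OC)c1OC
A9 | alternative 3 | pentacarbonyl[(1,2-dimethoxyethenyl)(methoxy)carbene]chromium, (CO)5Cr=C(OMe)C(OMe)=CHOMe | COC=C(OC)C(OC)=[Cr](=C=O)(=C=O)(=C=O)(=C=O)=C=O
A10 | alternative 3 | 4-[2,5-bis(benzyloxy)-3,4-dimethoxyphenyl]-3,5-bis(tert-butyldimethylsilyloxy)pent-1-yne (configured as C3 and C4 of the target) | C#C[C@H](O[Si](C)(C)C(C)(C)C)[C@@H](c1cc(OCc2ccccc2)c(OC)c(OC)c1OCc1ccccc1)CO[Si](C)(C)C(C)(C)C
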